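3 questions stand here, and they are really one count: how many chains share the monomer.

| flask | free monomer | protic impurity | initiator | remark | time |
|---|---|---|---|---|---|
| west | 1 M | 0.30 M | 0.50 mM | run made earlier |  |
| oak | 1.0 M | 0.300 M | 1.0 mM |  | 20 h |
| birch | 1.0 M | 0.300 M | 1.0 mM |  | 60 h |
west run (percent of the free monomer charged)

| time / h | monomer in chains / % | free monomer / % |
|---|---|---|
| 0.200 | 0.7 | 96.0 |
| 0.667 | 5.8 | 90.9 |
| 1.00 | 5.3 | 84.3 |
| 1.50 | 11.7 | 79.6 |
| 2.50 | 17.3 | 68.1 |
| 3.00 | 21.6 | 63.3 |
| 4.00 | 26.0 | 54.8 |

(standard deviation of a reading: 1 percentage point)
- the average divides the monomer in chains by the number of chains, living and dead together; two radicals that join make one chain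
- the analysis behind the earlier runs scatters by 1 percentage point, standard deviation
- the earlier runs do not show the number of chains; that part of a forecast is a guess
- no earlier run changes the charge of initiator; that part of a forecast is a guess
1. which of the two ends with the longer chains by the average number of monomer units in a chain (living and dead chains, two that joined counted as one) ("neither" if they lie within 10%) (oak / birch / neither)
2. average number of monomer units in a chain (living and dead chains, two that joined counted as one) at the end, oak
3. average number of monomer units in a chain (living and dead chains, two that joined counted as one) at the end, birch

Oak and birch are charged alike, so my decision is when to stop. The west run keeps 54.8% of its free monomer after 4.00 h. If oak merely held that decay, it would keep 4.94% at 20 h, and that is what birch's longer time has to gain.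

Now I write the balance of the initiator, the reagent charged in the smallest amount. I take each initiator spent to give two radicals, and two radicals that join make one chain, so I count one chain per initiator spent. The west run's missing 19.2% lies below the impurity's share, so I let each impurity take one monomer. The monomer left over, per initiator charged, comes to 700. This charge length, divided by the spent fraction of the initiator, is my estimate of the length, the number-average degree of polymerization, for a flask with nearly all of its free monomer reacted.

The runs do not show the spent fraction, so what follows is a guess. While that fraction is small I take it to grow in proportion to time, so I put birch's spending at about 3.00 times oak's. I stop at 20 h and expect oak's chains to be longer by that factor.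

The forecast says oak, with 2500 for oak and 1200 for birch, a ratio of 2.08. Its ground is “Initiator keeps making chains”.

The flask gives oak, with 4310 for oak and 1800 for birch. Oak keeps 84% of its initiator after 20.0 h and birch keeps 58% after 60.0 h. The spent fractions are therefore 16.5% and 41.7%, a ratio of 2.53, and oak's is less than the fraction 0.3 that the forecast's chains by 20 h make of the charge. The charge length over these fractions gives 4242 for oak and 1679 for birch.

    initiator → 2 initiating radical (k = 1.50 × 10⁻⁴ /min)
    free monomer + initiating radical → growing radical + monomer in chains (k = 2.70 × 10⁵ /M/min)
    free monomer + growing radical → monomer in chains + growing radical, rate k3*[growing radical]*[free monomer] (k = 74000 /M/min)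
    2 growing radical → dead chain (k = 3.00 × 10⁶ /M/s)
    protic impurity + free monomer → quenched substrate (k = 0.00480 /M/min)
    free monomer → decomposition product (k = 4.60 × 10⁻⁷ /min)

The neighbour flask is birch with 0.51 M of impurity. Its charge length is 490, and with 58% of its initiator left that gives 1167. The computed length is 1470, with 24% of its impurity still unbound.

The numbers in the tables are simulated with made-up constants; noise was put on by code.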